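Overview (azaphilone numbering: C1, O2, C3, C4, C4a, C5–Cl, C6=O, C7(Me)(OH), C8–OH, C8a; side chain C9–C15): target ⇐ tert-butyl ester 24 ⇐ gold-catalysed 6-endo-dig closure of the pyran (O2–C3) in the hydroxymethylidene cyclohexenone 23.
23 ⇐ silicon-tethered intramolecular Diels–Alder reaction of the 3-silyloxyfuran 21 under a chiral oxazaborolidinium catalyst, which forms C7–C8 and C4a–C8a together and sets C7 and C8; fluoride then removes silicon and opens the oxygen bridge.
Enabling feature: in the carbocycle (C4a, C5, C6, C7, C8, C8a) the C7 hydroxyl oxygen and C4a are 1,4-related across the C6 ketone, so joining them gives a furan whose diene is C7=C6–C5=C4a; C8, C8a and C1 are malondialdehyde enol, and the 1,3-related oxygens on C6 and C8 can be bridged by one silicon atom, which forces C8–O endo, i.e. trans to C7–O.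
21 ⇐ chlorofuranone 18 ⇐ Sonogashira union of dienyl iodide 8 (C13 from an Evans alkylation) with the furanone alkyne 16, made from ethyl lactate and bis(trimethylsilyl)butadiyne.
Ring order: furanone (temporary), then the carbocycle together with a temporary dioxasilinane and oxygen bridge (step 12), then the pyran (step 13).

Key step: step 12

Remark 1: the lactate-derived centre (future C7) is drawn (S) up to 18 but becomes planar in furan 21, so its integrity is irrelevant.
Remark 2: the enantiomer of the oxazaborolidinium catalyst that gives the (7S,8R) series is chosen by trial.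

Step 1
Reactants: 1 (R)-4-benzyl-3-propanoyl-1,3-oxazolidin-2-one; 2 tert-butyl bromoacetate
Product: 4 tert-butyl (3S)-4-[(4R)-4-benzyl-2-oxo-1,3-oxazolidin-3-yl]-3-methyl-4-oxobutanoate, via sodium Z-enolate 3 (not isolated)
Conditions: NaN(SiMe3)2, THF, −78 °C; then 2, −78 → −30 °C
Reagents that add atoms: none
Why: Evans alkylation, in which the chelated Z-enolate is alkylated on the face opposite to the benzyl group and so sets the (S) centre of the future C13.

Step 2
Reactants: 4 tert-butyl (3S)-4-[(4R)-4-benzyl-2-oxo-1,3-oxazolidin-3-yl]-3-methyl-4-oxobutanoate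
Product: 5 tert-butyl (3S)-4-hydroxy-3-methylbutanoate
Conditions: LiBH4, H2O (1 equiv), Et2O, 0 °C
Reagents that add atoms: none
Why: Reductive cleavage of the auxiliary, since the imide carbonyl is reduced much faster than the tert-butyl ester, whose bulk also slows lactonisation.

Step 3
Reactants: 5 tert-butyl (3S)-4-hydroxy-3-methylbutanoate
Product: 6 tert-butyl (3S)-3-methyl-4-oxobutanoate
Conditions: TEMPO (10 mol%), PhI(OAc)2, CH2Cl2, rt
Reagents that add atoms: none
Why: Oxoammonium (TEMPO) oxidation of a primary alcohol stops at the aldehyde under non-basic conditions, so the α-centre should not epimerise.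

Step 4
Reactants: 6 tert-butyl (3S)-3-methyl-4-oxobutanoate
Product: 7 tert-butyl (3S,4E)-3,5-dimethyl-6-oxohex-4-enoate
Conditions: toluene, 80 °C
Reagents that add atoms: 2-(triphenylphosphoranylidene)propanal, CC(C=O)=P(c1ccccc1)(c1ccccc1)c1ccccc1
Why: Wittig olefination with a formyl-stabilised ylide is E-selective and should give the trisubstituted (E)-enal.

Step 5
Reactants: 7 tert-butyl (3S,4E)-3,5-dimethyl-6-oxohex-4-enoate
Product: 8 tert-butyl (3S,4E,6E)-7-iodo-3,5-dimethylhepta-4,6-dienoate
Conditions: CrCl2, CHI3, THF, 0 °C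
Reagents that add atoms: iodoform, IC(I)I
Why: Takai olefination converts the aldehyde into the (E)-vinyl iodide through a geminal dichromium reagent and tolerates the ester.

Step 6
Reactants: 9 ethyl (S)-lactate
Product: 10 (2S)-2-hydroxy-N-methoxy-N-methylpropanamide
Conditions: MeNH(OMe)·HCl, i-PrMgCl, THF, −20 → 0 °C
Reagents that add atoms: N,O-dimethylhydroxylamine hydrochloride, CNOC.Cl
Why: Aminolysis of the ester by the magnesium amide (Weinreb amide formation) does not touch the stereocentre.

Step 7
Reactants: 10 (2S)-2-hydroxy-N-methoxy-N-methylpropanamide; 11 1,4-bis(trimethylsilyl)buta-1,3-diyne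
Product: 14 (2S)-2-hydroxy-7-(trimethylsilyl)hepta-4,6-diyn-3-one, via lithium 4-(trimethylsilyl)buta-1,3-diyn-1-ide 12 (not isolated), via chloromagnesium alkoxide 13 (not isolated)
Conditions: 11, MeLi·LiBr, Et2O, rt; 10, i-PrMgCl, THF, −20 °C; combine, −78 → 0 °C; aq. NH4Cl
Reagents that add atoms: none
Why: Weinreb ketone synthesis, in which the chelated tetrahedral adduct of the acetylide survives until work-up and prevents over-addition.

Step 8
Reactants: 14 (2S)-2-hydroxy-7-(trimethylsilyl)hepta-4,6-diyn-3-one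
Product: 15 (2S)-2-methyl-5-[(trimethylsilyl)ethynyl]furan-3(2H)-one
Conditions: (4-CF3C6H4)3PAuCl (2 mol%), AgOTf (2 mol%), toluene, rt
Reagents that add atoms: none
Why: Gold-catalysed 5-endo-dig hydroalkoxylation (cycloisomerisation of an α′-hydroxy ynone to a 3(2H)-furanone) puts the lactate oxygen on the ynone β-carbon, the only alkyne carbon within reach.

Step 9
Reactants: 15 (2S)-2-methyl-5-[(trimethylsilyl)ethynyl]furan-3(2H)-one
Product: 16 (2S)-4-chloro-2-methyl-5-[(trimethylsilyl)ethynyl]furan-3(2H)-one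
Conditions: N-chlorosuccinimide, MeCN, 0 °C
Reagents that add atoms: N-chlorosuccinimide, O=C1CCC(=O)N1Cl
Why: Electrophilic chlorination at the nucleophilic α-carbon of the vinylogous ester installs the future C5 chlorine before any other alkene is present.

Step 10
Reactants: 16 (2S)-4-chloro-2-methyl-5-[(trimethylsilyl)ethynyl]furan-3(2H)-one; 8 tert-butyl (3S,4E,6E)-7-iodo-3,5-dimethylhepta-4,6-dienoate
Product: 18 tert-butyl (3S,4E,6E)-9-[(5S)-3-chloro-5-methyl-4-oxo-4,5-dihydrofuran-2-yl]-3,5-dimethylnona-4,6-dien-8-ynoate, via 4-chloro-5-ethynyl-2-methylfuran-3(2H)-one 17 (not isolated)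
Conditions: Bu4NF, AcOH, THF, −20 °C; then 8, PdCl2(PPh3)2 (5 mol%), CuI (10 mol%), Et3N, 0 °C → rt
Reagents that add atoms: none
Why: Buffered fluoride removes the alkynyl silane and the terminal alkyne undergoes Sonogashira coupling with the vinyl iodide with retention of the alkene geometry, the ring chloride being inert at room temperature.

Step 11
Reactants: 18 tert-butyl (3S,4E,6E)-9-[(5S)-3-chloro-5-methyl-4-oxo-4,5-dihydrofuran-2-yl]-3,5-dimethylnona-4,6-dien-8-ynoate; 19 tetrabutylammonium (E)-3-oxoprop-1-en-1-olate (malondialdehyde tetrabutylammonium salt)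
Product: 21 tert-butyl (3S,4E,6E)-9-[3-chloro-4-({diisopropyl[(1E)-3-oxoprop-1-enyloxy]silyl}oxy)-5-methylfuran-2-yl]-3,5-dimethylnona-4,6-dien-8-ynoate, via furan-3-yloxy(diisopropyl)silyl triflate 20 (not isolated)
Conditions: i-Pr2Si(OTf)2, Et3N, CH2Cl2, −78 °C; then 19, −78 → −20 °C; pentane, filtration under argon, used at once
Reagents that add atoms: diisopropylsilyl bis(trifluoromethanesulfonate), CC(C)[Si](OS(=O)(=O)C(F)(F)F)(OS(=O)(=O)C(F)(F)F)C(C)C
Why: Soft enolisation with O-silylation gives the aromatic 3-silyloxyfuran and the second triflate is displaced by the enolate oxygen of malondialdehyde (synthesis of an unsymmetrical silyl bis-enol ether), the isopropyl groups suppressing double substitution by the furanone.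

Step 12
Reactants: 21 tert-butyl (3S,4E,6E)-9-[3-chloro-4-({diisopropyl[(1E)-3-oxoprop-1-enyloxy]silyl}oxy)-5-methylfuran-2-yl]-3,5-dimethylnona-4,6-dien-8-ynoate
Product: 23 tert-butyl (3S,4E,6E)-9-[(4S,5R)-2-chloro-4,5-dihydroxy-6-(hydroxymethylidene)-4-methyl-3-oxocyclohex-1-en-1-yl]-3,5-dimethylnona-4,6-dien-8-ynoate, via bridged cycloadduct 22 (not isolated)
Conditions: o-tolyl-CBS-oxazaborolidine (20 mol%) of the handedness required for (7S,8R)-22, Tf2NH (18 mol%), CH2Cl2, −78 → −40 °C; then Bu4NF, THF, −78 °C; AcOH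
Reagents that add atoms: none
Why: Proposed new method: the oxazaborolidinium cation binds the formyl oxygen of the β-silyloxy enal, the furan carbon bearing the methyl group (future C7, the nucleophilic end of the silyl enol ether) attacks the enal β-carbon (C8) and the enal α-carbon (C8a) closes onto the alkynyl-bearing furan carbon (C4a) in an asynchronous normal-demand intramolecular Diels–Alder reaction, after which fluoride cleaves both Si–O bonds and the freed C6 enolate expels the bridging oxygen (E1cB), which becomes the C7 hydroxyl. The closest known reaction types are silicon-tethered intramolecular Diels–Alder reactions, Lewis-acid-promoted intramolecular Diels–Alder reactions of furans, the opening of 3-oxyfuran cycloadducts to hydroxycyclohexenones and oxazaborolidinium-catalysed enantioselective Diels–Alder reactions of enals; new are the tether through two enol oxygens and its enantioselective use. The carbocycle closes by [4+2] cycloaddition, the temporary 1,3-dioxa-2-silinane closes with the C7–C8 bond and the oxygen bridge is the former furan oxygen, and both temporary rings are removed in the same flask. C7 and C8 are set together: their relative configuration by the three-atom O–Si–O tether, which can span only an endo C8–O (anti to the oxygen bridge, hence the trans-diol with methyl cis to the C8 hydroxyl), and their absolute configuration by the enal face that the catalyst leaves open; the centres at C8a and C4a are transient. The step needs regio-, endo- and facial selectivity: the first two are secured by the tether, because the enal β-carbon cannot reach the other furan terminus, and the third by the catalyst, helped by the slow thermal background reaction of the push-pull enal at −78 °C.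

Step 13
Reactants: 23 tert-butyl (3S,4E,6E)-9-[(4S,5R)-2-chloro-4,5-dihydroxy-6-(hydroxymethylidene)-4-methyl-3-oxocyclohex-1-en-1-yl]-3,5-dimethylnona-4,6-dien-8-ynoate
Product: 24 tert-butyl (3S,4E,6E)-7-[(7S,8R)-5-chloro-7,8-dihydroxy-7-methyl-6-oxo-7,8-dihydro-6H-isochromen-3-yl]-3,5-dimethylhepta-4,6-dienoate
Conditions: Ph3PAuNTf2 (5 mol%), CH2Cl2, 0 °C → rt
Reagents that add atoms: none
Why: Gold-catalysed 6-endo-dig cycloisomerisation of the enol oxygen onto the alkyne, the counterpart of the 2-alkynylbenzaldehyde route to azaphilones, closes the pyran at C3, the electrophilic δ-carbon of the ynenone.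

Step 14
Reactants: 24 tert-butyl (3S,4E,6E)-7-[(7S,8R)-5-chloro-7,8-dihydroxy-7-methyl-6-oxo-7,8-dihydro-6H-isochromen-3-yl]-3,5-dimethylhepta-4,6-dienoate
Product: 25 (3S,4E,6E)-7-[(7S,8R)-5-chloro-7,8-dihydroxy-7-methyl-6-oxo-7,8-dihydro-6H-isochromen-3-yl]-3,5-dimethylhepta-4,6-dienoic acid
Conditions: CF3CO2H, CH2Cl2, 0 °C
Reagents that add atoms: none
Why: Acidolysis of the tert-butyl ester with loss of isobutene, during which protonation of the vinylogous ester to a hydroxypyrylium ion should protect the C8 alcohol from ionisation.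

Compound list
1 | (R)-4-benzyl-3-propanoyl-1,3-oxazolidin-2-one | CCC(=O)N1[C@H](Cc2ccccc2)COC1=O | starting material
2 | tert-butyl bromoacetate | BrCC(=O)OC(C)(C)C | starting material
3 | sodium Z-enolate of 1 | [Na+].C/C=C(\[O-])N1[C@H](Cc2ccccc2)COC1=O | intermediate
4 | tert-butyl (3S)-4-[(4R)-4-benzyl-2-oxo-1,3-oxazolidin-3-yl]-3-methyl-4-oxobutanoate | O=C([C@@H](C)CC(=O)OC(C)(C)C)N1[C@H](Cc2ccccc2)COC1=O | intermediate
5 | tert-butyl (3S)-4-hydroxy-3-methylbutanoate | OC[C@@H](C)CC(=O)OC(C)(C)C | intermediate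
6 | tert-butyl (3S)-3-methyl-4-oxobutanoate | O=C[C@@H](C)CC(=O)OC(C)(C)C | intermediate
7 | tert-butyl (3S,4E)-3,5-dimethyl-6-oxohex-4-enoate | O=C/C(C)=C/[C@@H](C)CC(=O)OC(C)(C)C | intermediate
8 | tert-butyl (3S,4E,6E)-7-iodo-3,5-dimethylhepta-4,6-dienoate | I/C=C/C(C)=C/[C@@H](C)CC(=O)OC(C)(C)C | intermediate
9 | ethyl (S)-lactate | CCOC(=O)[C@H](C)O | starting material
10 | (2S)-2-hydroxy-N-methoxy-N-methylpropanamide | C[C@H](O)C(=O)N(C)OC | intermediate
11 | 1,4-bis(trimethylsilyl)buta-1,3-diyne | C[Si](C)(C)C#CC#C[Si](C)(C)C | starting material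
12 | lithium 4-(trimethylsilyl)buta-1,3-diyn-1-ide | [Li+].[C-]#CC#C[Si](C)(C)C | intermediate
13 | chloromagnesium alkoxide of 10 | C[C@H](O[Mg]Cl)C(=O)N(C)OC | intermediate
14 | (2S)-2-hydroxy-7-(trimethylsilyl)hepta-4,6-diyn-3-one | C[C@H](O)C(=O)C#CC#C[Si](C)(C)C | intermediate
15 | (2S)-2-methyl-5-[(trimethylsilyl)ethynyl]furan-3(2H)-one | C[C@@H]1OC(C#C[Si](C)(C)C)=CC1=O | intermediate
16 | (2S)-4-chloro-2-methyl-5-[(trimethylsilyl)ethynyl]furan-3(2H)-one | C[C@@H]1OC(C#C[Si](C)(C)C)=C(Cl)C1=O | intermediate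
17 | (2S)-4-chloro-5-ethynyl-2-methylfuran-3(2H)-one | C[C@@H]1OC(C#C)=C(Cl)C1=O | intermediate
18 | tert-butyl (3S,4E,6E)-9-[(5S)-3-chloro-5-methyl-4-oxo-4,5-dihydrofuran-2-yl]-3,5-dimethylnona-4,6-dien-8-ynoate | C[C@@H]1OC(C#C/C=C/C(C)=C/[C@@H](C)CC(=O)OC(C)(C)C)=C(Cl)C1=O | intermediate
19 | tetrabutylammonium (E)-3-oxoprop-1-en-1-olate (malondialdehyde tetrabutylammonium salt) | CCCC[N+](CCCC)(CCCC)CCCC.[O-]/C=C/C=O | starting material
20 | furan-3-yloxy(diisopropyl)silyl triflate derived from 18 | Cc1oc(C#C/C=C/C(C)=C/[C@@H](C)CC(=O)OC(C)(C)C)c(Cl)c1O[Si](C(C)C)(C(C)C)OS(=O)(=O)C(F)(F)F | intermediate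
21 | tert-butyl (3S,4E,6E)-9-[3-chloro-4-({diisopropyl[(1E)-3-oxoprop-1-enyloxy]silyl}oxy)-5-methylfuran-2-yl]-3,5-dimethylnona-4,6-dien-8-ynoate | Cc1oc(C#C/C=C/C(C)=C/[C@@H](C)CC(=O)OC(C)(C)C)c(Cl)c1O[Si](C(C)C)(C(C)C)O/C=C/C=O | intermediate
22 | silicon-bridged 7-oxabicyclo[2.2.1]hept-2-ene cycloadduct of 21: oxygen bridge between C7 and C4a, C8–O endo and tied through Si(i-Pr)2 to the C6 enol oxygen, formyl at C8a exo, (7S,8R) | ClC1=C2O[Si](C(C)C)(C(C)C)O[C@@H]3[C@@H](C=O)[C@@]1(C#C/C=C/C(C)=C/[C@@H](C)CC(=O)OC(C)(C)C)O[C@]23C | intermediate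
23 | tert-butyl (3S,4E,6E)-9-[(4S,5R)-2-chloro-4,5-dihydroxy-6-(hydroxymethylidene)-4-methyl-3-oxocyclohex-1-en-1-yl]-3,5-dimethylnona-4,6-dien-8-ynoate (enol tautomer of the C1 aldehyde, geometry of the enol not fixed) | O=C1C(Cl)=C(C#C/C=C/C(C)=C/[C@@H](C)CC(=O)OC(C)(C)C)C(=CO)[C@@H](O)[C@]1(C)O | intermediate
24 | tert-butyl (3S,4E,6E)-7-[(7S,8R)-5-chloro-7,8-dihydroxy-7-methyl-6-oxo-7,8-dihydro-6H-isochromen-3-yl]-3,5-dimethylhepta-4,6-dienoate | CC(/C=C/C1=CC2=C(Cl)C(=O)[C@@](C)(O)[C@H](O)C2=CO1)=C\[C@@H](C)CC(=O)OC(C)(C)C | intermediate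
25 | (3S,4E,6E)-7-[(7S,8R)-5-chloro-7,8-dihydroxy-7-methyl-6-oxo-7,8-dihydro-6H-isochromen-3-yl]-3,5-dimethylhepta-4,6-dienoic acid (CNP0532378.1) | CC(/C=C/C1=CC2=C(Cl)C(=O)[C@@](C)(O)[C@H](O)C2=CO1)=C\[C@@H](C)CC(=O)O | target

Total step count: 14. Longest linear sequence: 10 steps (steps 1–5 and 10–14).

Steps most likely to fail

1. Step 12 (Proposed new method). The cycloaddition may stop after the first C–C bond and lose the silyloxy group by β-elimination, the catalyst may discriminate the enal faces poorly, or the strained adduct may revert before the fluoride quench. The fallback uses known chemistry, sets out from 18 and comes back at 23, forming the two bonds in separate operations. Deprotonation of 18 with LiN(SiMe3)2 (THF, −78 °C) should give the lithium furan-3-olate F1. Its aldol addition to 3,3-dimethoxypropanal at the oxygen-bearing ring carbon should give the 2,2-disubstituted furanone aldol adduct F2. Aqueous CF3CO2H in THF should free the β-hydroxy aldehyde F3, whose enol adds 6-endo to the chlorinated β-carbon of the vinylogous ester and expels the ring oxygen (Michael addition with β-elimination). All four 7,8-stereoisomers are to be expected; because C13 is fixed they are diastereomers, and 23 would be separated by preparative HPLC or by lipase-mediated acylation of the C8 hydroxyl.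

2. Step 11. Silicon may be substituted twice by the furanone, or the bis-enol ether may hydrolyse during handling. The fallback reverses the order of the two Si–O bond formations, sets out from 19 and comes back at 21. Treating 19 with an excess of i-Pr2SiCl2 and removing the excess in vacuum should leave (E)-3-{[chloro(diisopropyl)silyl]oxy}prop-2-enal F4. F4 is then coupled with 18 under Et3N and catalytic DMAP in CH2Cl2, the sequential chlorosilane method used for unsymmetrical silyl bis-enol ethers.

3. Step 10. Under the basic coupling conditions the electron-poor ethynylfuranone may enolise, suffer conjugate addition or homocouple. The fallback masks the furanone as an aromatic silyl furan during the coupling, sets out from 16 and comes back at 18. t-BuMe2SiOTf and Et3N should give tert-butyl{[4-chloro-2-methyl-5-((trimethylsilyl)ethynyl)furan-3-yl]oxy}dimethylsilane F5. AgNO3 (cat.) in aqueous acetone should remove the alkynyl silane to give tert-butyl[(4-chloro-5-ethynyl-2-methylfuran-3-yl)oxy]dimethylsilane F6. Sonogashira coupling of F6 with 8 (PdCl2(PPh3)2, CuI, Et3N) should give the coupled silyloxyfuran F7, and Bu4NF with AcOH returns the furanone 18.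

Further compounds
F1 | step 12 | lithium furan-3-olate of 18 | [Li+].Cc1oc(C#C/C=C/C(C)=C/[C@@H](C)CC(=O)OC(C)(C)C)c(Cl)c1[O-]
F2 | step 12 | tert-butyl (3S,4E,6E)-9-[3-chloro-5-(1-hydroxy-3,3-dimethoxypropyl)-5-methyl-4-oxo-4,5-dihydrofuran-2-yl]-3,5-dimethylnona-4,6-dien-8-ynoate (mixture at the two new centres) | COC(OC)CC(O)C1(C)OC(C#C/C=C/C(C)=C/[C@@H](C)CC(=O)OC(C)(C)C)=C(Cl)C1=O
F3 | step 12 | tert-butyl (3S,4E,6E)-9-[3-chloro-5-(1-hydroxy-3-oxopropyl)-5-methyl-4-oxo-4,5-dihydrofuran-2-yl]-3,5-dimethylnona-4,6-dien-8-ynoate (mixture at the two new centres) | O=CCC(O)C1(C)OC(C#C/C=C/C(C)=C/[C@@H](C)CC(=O)OC(C)(C)C)=C(Cl)C1=O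
F4 | step 11 | (E)-3-{[chloro(diisopropyl)silyl]oxy}prop-2-enal | CC(C)[Si](Cl)(C(C)C)O/C=C/C=O
F5 | step 10 | tert-butyl{[4-chloro-2-methyl-5-((trimethylsilyl)ethynyl)furan-3-yl]oxy}dimethylsilane | Cc1oc(C#C[Si](C)(C)C)c(Cl)c1O[Si](C)(C)C(C)(C)C
F6 | step 10 | tert-butyl[(4-chloro-5-ethynyl-2-methylfuran-3-yl)oxy]dimethylsilane | Cc1oc(C#C)c(Cl)c1O[Si](C)(C)C(C)(C)C
F7 | step 10 | tert-butyl (3S,4E,6E)-9-{4-[(tert-butyldimethylsilyl)oxy]-3-chloro-5-methylfuran-2-yl}-3,5-dimethylnona-4,6-dien-8-ynoate | Cc1oc(C#C/C=C/C(C)=C/[C@@H](C)CC(=O)OC(C)(C)C)c(Cl)c1O[Si](C)(C)C(C)(C)C
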